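**Retrosynthetic overview**

1. Target ⇐ LiOH unmasking ⇐ C3 aroylation (vinyllithium plus silyl-protected 3-hydroxybenzoyl chloride) ⇐ bridgehead C1 prenylation of a bicyclo[3.3.1]nonane methyl vinylogous ester that still has C1–H.
2. Key disconnection: the bond from bridgehead C1 to the adjacent quaternary C8 (methyl, 4-methylpent-3-enyl), with the C9 ketone spanning C1 and C5. It maps onto a cis-fused hydrindanol in which C8 still sits on carbinol C9 and C1 is the free α′-CH2 of the C2–C3–C4 vinylogous ester; an iodane-triggered 1,2-shift of C8 from C9 to C1 turns the cyclopentane into ring X.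
3. Hydrindanol ⇐ intramolecular aldol of a 1,3-diketone dianion (C1 onto C9, closing ring Y) ⇐ 2-acetyl-2-prenylcyclopentanone; C5 is acylated before it is prenylated so that ring Y ends up syn to the C7 prenyl.
4. Cyclopentanone ⇐ copper-catalysed asymmetric conjugate addition with enolate methylation on 2-homoprenylcyclopent-2-enone (sets C7, then C8) ⇐ cyclopent-2-enone by α-iodination and Negishi coupling.
5. Ring order: cyclopentane (purchased) → ring Y (aldol, step 8) → ring X (ring expansion, step 10).

Key step: step 10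

Convention: C1–C9 follow the bicyclo[3.3.1]nonane numbering of the target (C1, C5 bridgeheads; C9 bridging ketone; C2–C4 enolised diketone; C7 CH–prenyl; C8 methyl/homoprenyl carbon). β is the face of the five-membered ring (later ring X) that carries the C8 methyl; α is the face that carries the C7 prenyl and the C8 homoprenyl.

Assumption: the antipode of the carbene ligand in step 3 is chosen to deliver the (3S) adduct; all later stereocentres follow from it by substrate control.

**Route**

Step 1
Reactants: 1 cyclopent-2-en-1-one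
Product: 2 2-iodocyclopent-2-en-1-one
Conditions: I2, K2CO3, DMAP (cat.), THF/H2O 1:1, rt
Reagents that add atoms: iodine, II
Why: Amine-mediated α-iodination of an enone (Baylis–Hillman-type addition of DMAP, iodination of the enolate, elimination) places the halogen at C2 only.

Step 2
Reactants: 2 2-iodocyclopent-2-en-1-one; 3 5-bromo-2-methylpent-2-ene
Product: 5 2-(4-methylpent-3-en-1-yl)cyclopent-2-en-1-one, via (4-methylpent-3-enyl)zinc bromide 4 (not isolated)
Conditions: 3, Zn dust, LiCl, THF, 50 °C; then 2, Pd2(dba)3 (2 mol %), tri(2-furyl)phosphine (8 mol %), THF/DMF, rt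
Reagents that add atoms: none
Why: Zinc insertion into the primary bromide and Negishi coupling with the α-iodoenone (fast oxidative addition of zerovalent palladium into the vinyl C–I bond; the alkylzinc does not add to the enone) should put the homoprenyl chain on the α-carbon.

Step 3
Reactants: 5 2-(4-methylpent-3-en-1-yl)cyclopent-2-en-1-one; 6 4-bromo-2-methylbut-1-ene
Product: 9 (2S,3S)-2-methyl-3-(3-methylbut-3-en-1-yl)-2-(4-methylpent-3-en-1-yl)cyclopentan-1-one, via (3-methylbut-3-enyl)magnesium bromide 7 (not isolated), via bromomagnesium enolate 8 (not isolated)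
Conditions: 6, Mg, Et2O; then 5, Cu(OTf)2 (3 mol %), chiral hydroxyalkyl imidazolinium salt (N-heterocyclic carbene precursor, 4 mol %), Et2O, −30 °C; then MeI, DMPU, −30 °C → rt
Reagents that add atoms: iodomethane, CI
Why: Copper-catalysed asymmetric conjugate addition of a primary alkyl Grignard reagent to a 2-alkylcyclopentenone sets C7 by ligand control of the enone face, and the regiodefined magnesium enolate is methylated anti to the new C7 chain, which fixes C8 with methyl trans and homoprenyl cis to that chain.

Step 4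
Reactants: 9 (2S,3S)-2-methyl-3-(3-methylbut-3-en-1-yl)-2-(4-methylpent-3-en-1-yl)cyclopentan-1-one
Product: 10 (2S,3R)-2-methyl-3-(3-methylbut-2-en-1-yl)-2-(4-methylpent-3-en-1-yl)cyclopentan-1-one
Conditions: Co(salen)Cl [salen = N,N′-bis(3,5-di-tert-butylsalicylidene)cyclohexane-1,2-diamine dianion; trivalent cobalt] (3 mol %), PhSiH3 (6 mol %), benzene, rt
Reagents that add atoms: none
Why: Cobalt hydride hydrogen-atom-transfer isomerisation moves the 1,1-disubstituted alkene by one position into the more stable trisubstituted prenyl alkene, which has no E/Z issue, while the homoprenyl alkene is already in its most stable position and no stereocentre is touched.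

Step 5
Reactants: 10 (2S,3R)-2-methyl-3-(3-methylbut-2-en-1-yl)-2-(4-methylpent-3-en-1-yl)cyclopentan-1-one
Product: 11 (2S,3S)-5-acetyl-2-methyl-2-(4-methylpent-3-en-1-yl)-3-(3-methylbut-2-en-1-yl)cyclopentan-1-one (C5 epimers and enol)
Conditions: MgBr2·OEt2, i-Pr2NEt, 1-acetylbenzotriazole, CH2Cl2, rt
Reagents that add atoms: 1-acetyl-1H-benzotriazole, CC(=O)n1nnc2ccccc12
Why: Soft enolisation (magnesium chelate, amine base) and Claisen-type C-acylation by the acylbenzotriazole can occur only at C5 because C8 is quaternary, so a single β-diketone should form without any alkoxide that could cleave it.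

Step 6
Reactants: 11 (2S,3S)-5-acetyl-2-methyl-2-(4-methylpent-3-en-1-yl)-3-(3-methylbut-2-en-1-yl)cyclopentan-1-one; 12 prenyl bromide (1-bromo-3-methylbut-2-ene)
Product: 13 (2S,3S,5S)-5-acetyl-2-methyl-2-(4-methylpent-3-en-1-yl)-3,5-bis(3-methylbut-2-en-1-yl)cyclopentan-1-one
Conditions: K2CO3, acetone, rt → 40 °C
Reagents that add atoms: none
Why: C-alkylation of the stabilised β-diketone enolate by an allylic bromide should take place on the β face of the planar C5, anti to the C7 prenyl and the C8 homoprenyl, so the acetyl group (future C4) is left on the α face syn to the C7 prenyl and the new prenyl is β.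

Step 7
Reactants: 13 (2S,3S,5S)-5-acetyl-2-methyl-2-(4-methylpent-3-en-1-yl)-3,5-bis(3-methylbut-2-en-1-yl)cyclopentan-1-one
Product: 14 1-[(1S,3S,4S)-3-methyl-3-(4-methylpent-3-en-1-yl)-1,4-bis(3-methylbut-2-en-1-yl)-2-oxocyclopentyl]butane-1,3-dione
Conditions: MgBr2·OEt2, i-Pr2NEt, 1-acetylbenzotriazole, CH2Cl2, rt
Reagents that add atoms: 1-acetyl-1H-benzotriazole, CC(=O)n1nnc2ccccc12
Why: The acetyl methyl group is the only enolisable position left (C5 and C8 are quaternary), so magnesium-chelate soft enolisation and C-acylation should give the 1,3,5-triketone without the retro-Claisen cleavage that alkoxide bases would cause on this non-enolisable β-diketone.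

Step 8
Reactants: 14 1-[(1S,3S,4S)-3-methyl-3-(4-methylpent-3-en-1-yl)-1,4-bis(3-methylbut-2-en-1-yl)-2-oxocyclopentyl]butane-1,3-dione
Product: 16 cis-fused hydrindanol dione (C9–OH β; C5 prenyl β), via dilithium diketone dianion 15 (not isolated)
Conditions: LDA (2.3 equiv), THF, −78 → 0 °C; AcOH quench at −78 °C
Reagents that add atoms: none
Why: Double deprotonation gives the Hauser-type 1,3-diketone dianion whose terminal carbon C1 adds to the C9 ketone in an intramolecular aldol (6-exo-trig), and because the tether hangs from the α face of C5 it can reach C9 only from that face, which makes the ring fusion cis and sets C9 with OH β.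

Step 9
Reactants: 16 cis-fused hydrindanol dione
Product: 18 cis-fused hydrindanol vinylogous ester (C4–OMe; C2 ketone; C1 methylene; C9–OH β), via lithium diketonate 17 (not isolated)
Conditions: LiHMDS (1.05 equiv), THF, −78 °C; then Me2SO4, −78 °C → rt
Reagents that add atoms: dimethyl sulfate, COS(=O)(=O)OC
Why: O-Methylation of the lithium diketonate by a hard electrophile should occur at the free O4 because the C9 hydroxyl holds the lithium at O2 in a six-membered chelate, which gives the vinylogous ester with C2 as the ketone and C1 as its α′-methylene.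

Step 10
Reactants: 18 cis-fused hydrindanol vinylogous ester
Product: 21 bicyclo[3.3.1]nonane methyl vinylogous ester with C1–H bridgehead, via dilithium enolate-alkoxide 19 (not isolated), via C1-iodanyl ketone 20 (not isolated)
Conditions: LDA (2.2 equiv), THF, −78 °C; then PhI(OAc)2, −78 → 0 °C
Reagents that add atoms: none
Why: LDA removes the hydroxyl proton and one α′-proton at C1 to give the cross-conjugated dilithium enolate-alkoxide 19, whose enolate carbon attacks trivalent iodine with loss of acetate to give the C1-iodanyl ketone 20; departure of iodobenzene is coupled to a 1,2-shift of C8 from C9 to C1 while the C9 alkoxide collapses to the ketone, the closest known reaction type being the hypervalent-iodine oxidative semipinacol ring expansion of fused β-hydroxy vinylogous esters to bicyclo[3.3.1]nonane-2,4,9-trione enol ethers. Ring X (C1–C8–C7–C6–C5–C9) is closed not by an end-to-end cyclisation but by this suprafacial 1,2-alkyl shift, which inserts C1 into the C9–C8 bond of the cyclopentane (five- to six-membered ring expansion) and turns the fused system into the bridged one. The new stereocentre C1 is formed with inversion at C1 (C8 enters anti to the departing iodane) and is in any case the only configuration the bridged bicycle allows, while C8 migrates with retention so that its methyl/homoprenyl arrangement is carried over unchanged. The step needs C8, and not the ring-fusion carbon C5 (ring contraction) or the oxygen (epoxide), to lie anti to the C1–I bond: the lithium bridge between O9 and O2 keeps the C9–O bond near the enolate plane and so makes C9–C8 the axial bond, and the iodane can reach C1 only from the β face because the α face is screened by the cyclopentane with its C8 homoprenyl and C7 prenyl, which places C1–I antiperiplanar to C9–C8 and gauche to both C9–O and C9–C5. The C1=C2 enolate cannot undergo retro-aldol cleavage and the electron-rich quaternary C8 is a good migrating group, so the C1–C8 bond next to a quaternary centre should form without any intermolecular attack on C8.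

Step 11
Reactants: 21 bicyclo[3.3.1]nonane methyl vinylogous ester with C1–H bridgehead; 12 prenyl bromide
Product: 23 C1-prenylated bicyclo[3.3.1]nonane methyl vinylogous ester, via bridgehead C1-lithio species 22 (not isolated)
Conditions: LDA (1.5 equiv), THF, −78 °C; then prenyl bromide, −78 °C → rt
Reagents that add atoms: none
Why: Bridgehead deprotonation of C1–H, which is flanked by the C9 and C2 carbonyls, by LDA (which leaves the vinylic C3–H alone) gives a configurationally locked bridgehead carbanion that the allylic bromide should alkylate with retention, as in known bridgehead prenylations of bicyclo[3.3.1]nonane-2,4,9-trione enol ethers.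

Step 12
Reactants: 24 3-hydroxybenzoic acid
Product: 25 tert-butyldimethylsilyl 3-[(tert-butyldimethylsilyl)oxy]benzoate
Conditions: TBSCl (2.3 equiv), imidazole, DMF, rt
Reagents that add atoms: tert-butyldimethylsilyl chloride, CC(C)(C)[Si](C)(C)Cl
Why: Silylation of both the phenol and the carboxylic acid protects the phenol and prepares the acid for activation under neutral conditions.

Step 13
Reactants: 25 tert-butyldimethylsilyl 3-[(tert-butyldimethylsilyl)oxy]benzoate
Product: 26 3-[(tert-butyldimethylsilyl)oxy]benzoyl chloride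
Conditions: (COCl)2, DMF (cat.), CH2Cl2, 0 °C → rt
Reagents that add atoms: oxalyl chloride, O=C(Cl)C(=O)Cl
Why: Silyl esters are converted directly into acid chlorides by oxalyl chloride/DMF (Vilsmeier activation with loss of TBSCl) without any HCl, so the aryl silyl ether should survive.

Step 14
Reactants: 23 C1-prenylated bicyclo[3.3.1]nonane methyl vinylogous ester; 26 3-[(tert-butyldimethylsilyl)oxy]benzoyl chloride
Product: 28 C3-aroylated bicyclic methyl vinylogous ester (silyl-protected), via C3-vinyllithium 27 (not isolated)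
Conditions: LiTMP (3 equiv), THF, −78 °C; then 26, −78 → 0 °C
Reagents that add atoms: none
Why: With both bridgeheads quaternary the only acidic hydrogen is the vinylic C3–H of the β-methoxy enone, so LiTMP should give the vinyllithium, which is C-acylated by the aroyl chloride (known C3 acylation of these enol ethers).

Step 15
Reactants: 28 C3-aroylated bicyclic methyl vinylogous ester (silyl-protected)
Product: 29 CNP0406274.1
Conditions: LiOH·H2O, 1,4-dioxane/H2O, 90 °C; then aq. HCl
Reagents that add atoms: lithium hydroxide, [Li+].[OH-]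
Why: Hydroxide should add to C4 of the doubly activated vinylogous ester and expel methoxide (addition–elimination) and also cleave the aryl silyl ether at silicon, and acidification gives the enolised triketone with all stereocentres (quaternary, or non-enolisable C7) untouched.

**Compound list**

1 | cyclopent-2-en-1-one | O=C1C=CCC1 | starting material
2 | 2-iodocyclopent-2-en-1-one | O=C1CCC=C1I | intermediate
3 | 5-bromo-2-methylpent-2-ene | CC(C)=CCCBr | starting material
4 | (4-methylpent-3-enyl)zinc bromide | CC(C)=CCC[Zn]Br | intermediate (not isolated)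
5 | 2-(4-methylpent-3-en-1-yl)cyclopent-2-en-1-one | CC(C)=CCCC1=CCCC1=O | intermediate
6 | 4-bromo-2-methylbut-1-ene | C=C(C)CCBr | starting material
7 | (3-methylbut-3-enyl)magnesium bromide | C=C(C)CC[Mg]Br | intermediate (not isolated)
8 | bromomagnesium enolate of the conjugate adduct (C7 set, enolate C8=C9) | CC(C)=CCCC1=C(O[Mg]Br)CC[C@@H]1CCC(C)=C | intermediate (not isolated)
9 | (2S,3S)-2-methyl-3-(3-methylbut-3-en-1-yl)-2-(4-methylpent-3-en-1-yl)cyclopentan-1-one (methyl trans to the C3 chain) | CC(C)=CCC[C@@]1(C)[C@@H](CCC(C)=C)CCC1=O | intermediate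
10 | (2S,3R)-2-methyl-3-(3-methylbut-2-en-1-yl)-2-(4-methylpent-3-en-1-yl)cyclopentan-1-one (methyl β; prenyl and homoprenyl α) | CC(C)=CCC[C@@]1(C)[C@@H](CC=C(C)C)CCC1=O | intermediate
11 | (2S,3S)-5-acetyl-2-methyl-2-(4-methylpent-3-en-1-yl)-3-(3-methylbut-2-en-1-yl)cyclopentan-1-one (C5 epimers and enol) | CC(C)=CCC[C@@]1(C)[C@@H](CC=C(C)C)CC(C(C)=O)C1=O | intermediate
12 | prenyl bromide (1-bromo-3-methylbut-2-ene) | CC(C)=CCBr | starting material
13 | (2S,3S,5S)-5-acetyl-2-methyl-2-(4-methylpent-3-en-1-yl)-3,5-bis(3-methylbut-2-en-1-yl)cyclopentan-1-one (C5 prenyl β, acetyl α) | CC(C)=CCC[C@@]1(C)[C@@H](CC=C(C)C)C[C@@](CC=C(C)C)(C(C)=O)C1=O | intermediate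
14 | 1-[(1S,3S,4S)-3-methyl-3-(4-methylpent-3-en-1-yl)-1,4-bis(3-methylbut-2-en-1-yl)-2-oxocyclopentyl]butane-1,3-dione | CC(C)=CCC[C@@]1(C)[C@@H](CC=C(C)C)C[C@@](CC=C(C)C)(C(=O)CC(C)=O)C1=O | intermediate
15 | dilithium dianion of 14 (bis-enolate C4(OLi)=C3–C2(OLi)=C1H2) | CC(C)=CCC[C@@]1(C)[C@@H](CC=C(C)C)C[C@@](CC=C(C)C)(C(O[Li])=CC(O[Li])=C)C1=O | intermediate (not isolated)
16 | cis-fused hydrindanol dione: 7a-hydroxy-1-methyl-1-(4-methylpent-3-en-1-yl)-2,3a-bis(3-methylbut-2-en-1-yl)hexahydro-1H-indene-4,6(5H)-dione; C9–OH, C5 prenyl and C8 methyl β; C7 prenyl and C8 homoprenyl α | CC(C)=CCC[C@@]1(C)[C@@H](CC=C(C)C)C[C@@]2(CC=C(C)C)C(=O)CC(=O)C[C@@]12O | intermediate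
17 | lithium diketonate of 16 (lithium held at O2 by the C9 hydroxyl) | CC(C)=CCC[C@@]1(C)[C@@H](CC=C(C)C)C[C@@]2(CC=C(C)C)C(=O)C=C(O[Li])C[C@@]12O | intermediate (not isolated)
18 | cis-fused hydrindanol vinylogous ester: 7a-hydroxy-4-methoxy-1-methyl-1-(4-methylpent-3-en-1-yl)-2,3a-bis(3-methylbut-2-en-1-yl)-1,2,3,3a,7,7a-hexahydro-6H-inden-6-one; same relative configuration as 16 | CC(C)=CCC[C@@]1(C)[C@@H](CC=C(C)C)C[C@@]2(CC=C(C)C)C(OC)=CC(=O)C[C@@]12O | intermediate
19 | dilithium enolate-alkoxide of 18 (C1=C2 enolate, C9 alkoxide) | CC(C)=CCC[C@@]1(C)[C@@H](CC=C(C)C)C[C@@]2(CC=C(C)C)C(OC)=CC(O[Li])=C[C@@]12O[Li] | intermediate (not isolated)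
20 | C1-[acetoxy(phenyl)iodanyl] ketone, iodane on the β face of C1 (cis to C9–O, anti to C9–C8) | CC(C)=CCC[C@@]1(C)[C@@H](CC=C(C)C)C[C@@]2(CC=C(C)C)C(OC)=CC(=O)[C@H](I(OC(C)=O)c3ccccc3)[C@@]12O[Li] | intermediate (not isolated)
21 | 4-methoxy-8-methyl-8-(4-methylpent-3-en-1-yl)-5,7-bis(3-methylbut-2-en-1-yl)bicyclo[3.3.1]non-3-ene-2,9-dione; C1–H bridgehead; C2–C4 bridge on the α side of ring X, cis to the C7 prenyl and C8 homoprenyl; C8 methyl β | CC(C)=CCC[C@@]1(C)[C@@H](CC=C(C)C)C[C@]2(CC=C(C)C)C(=O)[C@H]1C(=O)C=C2OC | intermediate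
22 | bridgehead C1-lithio derivative of 21 | CC(C)=CCC[C@@]1(C)[C@@H](CC=C(C)C)C[C@]2(CC=C(C)C)C(=O)[C@@]1([Li])C(=O)C=C2OC | intermediate (not isolated)
23 | 4-methoxy-8-methyl-8-(4-methylpent-3-en-1-yl)-1,5,7-tris(3-methylbut-2-en-1-yl)bicyclo[3.3.1]non-3-ene-2,9-dione; configuration as in 21 | CC(C)=CCC[C@@]1(C)[C@@H](CC=C(C)C)C[C@]2(CC=C(C)C)C(=O)[C@@]1(CC=C(C)C)C(=O)C=C2OC | intermediate
24 | 3-hydroxybenzoic acid | O=C(O)c1cccc(O)c1 | starting material
25 | tert-butyldimethylsilyl 3-[(tert-butyldimethylsilyl)oxy]benzoate | CC(C)(C)[Si](C)(C)OC(=O)c1cccc(O[Si](C)(C)C(C)(C)C)c1 | intermediate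
26 | 3-[(tert-butyldimethylsilyl)oxy]benzoyl chloride | O=C(Cl)c1cccc(O[Si](C)(C)C(C)(C)C)c1 | intermediate
27 | C3-lithio derivative of 23 (vinyllithium) | CC(C)=CCC[C@@]1(C)[C@@H](CC=C(C)C)C[C@]2(CC=C(C)C)C(=O)[C@@]1(CC=C(C)C)C(=O)C([Li])=C2OC | intermediate (not isolated)
28 | 3-{3-[(tert-butyldimethylsilyl)oxy]benzoyl}-4-methoxy-8-methyl-8-(4-methylpent-3-en-1-yl)-1,5,7-tris(3-methylbut-2-en-1-yl)bicyclo[3.3.1]non-3-ene-2,9-dione; configuration as in 21 | CC(C)=CCC[C@@]1(C)[C@@H](CC=C(C)C)C[C@]2(CC=C(C)C)C(=O)[C@@]1(CC=C(C)C)C(=O)C(C(=O)c1cccc(O[Si](C)(C)C(C)(C)C)c1)=C2OC | intermediate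
29 | CNP0406274.1: 4-hydroxy-3-(3-hydroxybenzoyl)-8-methyl-8-(4-methylpent-3-en-1-yl)-1,5,7-tris(3-methylbut-2-en-1-yl)bicyclo[3.3.1]non-3-ene-2,9-dione; C7 prenyl and C8 homoprenyl cis to the C2–C4 bridge, C8 methyl anti | CC(C)=CCC[C@@]1(C)[C@@H](CC=C(C)C)C[C@]2(CC=C(C)C)C(=O)[C@@]1(CC=C(C)C)C(=O)C(C(=O)c1cccc(O)c1)=C2O | target

**Step count**

Total: 15 steps. Longest linear sequence: 13 steps (steps 1–11, 14, 15); steps 12–13 make the acid chloride for the convergent step 14.

**Steps most likely to fail, with fallbacks**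

Step 9 (regiochemistry of the enol ether). The sulfate may be attacked by the less hindered O2, or by both oxygens or by C3, so that the enol ether sits on the wrong carbonyl and C1 is no longer α′ to a ketone. Fallback, from 16 back to 18: 16 is treated with Et2BOMe (THF, rt), which ties the C9 oxygen and O2 into a six-membered boron chelate, the diethylboron chelate of the hydrindanol dione F1, in which the C4 enol OH is the only acidic oxygen left. CH2N2 (Et2O, 0 °C) should methylate that oxygen to the diethylboron chelate of the vinylogous ester F2, and repeated evaporation from MeOH removes boron and returns 18.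

Step 10 (key ring expansion). The C9 alkoxide may exchange onto iodine and fragment, the enolate may dimerise oxidatively, or the ring-fusion bond C9–C5 may migrate if the iodane ends up equatorial. Fallback, from 18 back to 21: the same dilithium enolate-alkoxide (LDA 2.2 equiv, THF, −78 °C) is brominated with NBS and quenched cold with AcOH to give the C1 β-bromo hydrindanol vinylogous ester F3. The halohydrin-type semipinacol shift is then triggered separately with a silver salt (Ag2CO3, CH2Cl2, dark, rt), bromide leaving anti to C9–C8, to give 21.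

Step 11 (bridgehead prenylation). Deprotonation may occur at the vinylic C3 instead of the hindered C1 (next to quaternary C8), and the bridgehead carbanion may be captured slowly or on oxygen. Fallback, from 21 back to 23:
- C3 is first blocked as a vinylsilane (LiTMP, THF, −78 °C; TMSCl) to give the C3-trimethylsilyl bicycle F4.
- LDA and then I2 (THF, −78 °C) give the bridgehead C1-iodo C3-trimethylsilyl bicycle F5.
- Keck radical allylation (allyltributylstannane, Et3B/air, benzene, rt) gives the C1-allyl C3-trimethylsilyl bicycle F6 by way of the bridgehead radical.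
- Cross-metathesis with 2-methylbut-2-ene (second-generation Grubbs catalyst, CH2Cl2, 40 °C; the prenyl and homoprenyl alkenes are degenerate partners) gives the C1-prenyl C3-trimethylsilyl bicycle F7.
- TBAF (THF, 0 °C) removes the silyl group and returns 23.

**Further compounds**

F1 | step 9 | diethylboron chelate of the hydrindanol dione (C9–O–BEt2 coordinated by O2; C4 enol) | CC(C)=CCC[C@@]1(C)[C@@H](CC=C(C)C)C[C@@]2(CC=C(C)C)C(O)=CC(=O)C[C@@]12OB(CC)CC
F2 | step 9 | diethylboron chelate of the vinylogous ester (C4–OMe; C9–O–BEt2 coordinated by O2) | CC(C)=CCC[C@@]1(C)[C@@H](CC=C(C)C)C[C@@]2(CC=C(C)C)C(OC)=CC(=O)C[C@@]12OB(CC)CC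
F3 | step 10 | C1 β-bromo hydrindanol vinylogous ester (bromine cis to C9–OH, anti to C9–C8) | CC(C)=CCC[C@@]1(C)[C@@H](CC=C(C)C)C[C@@]2(CC=C(C)C)C(OC)=CC(=O)[C@H](Br)[C@@]12O
F4 | step 11 | C3-trimethylsilyl bicycle (C1–H) | CC(C)=CCC[C@@]1(C)[C@@H](CC=C(C)C)C[C@]2(CC=C(C)C)C(=O)[C@H]1C(=O)C([Si](C)(C)C)=C2OC
F5 | step 11 | bridgehead C1-iodo C3-trimethylsilyl bicycle | CC(C)=CCC[C@@]1(C)[C@@H](CC=C(C)C)C[C@]2(CC=C(C)C)C(=O)[C@@]1(I)C(=O)C([Si](C)(C)C)=C2OC
F6 | step 11 | C1-allyl C3-trimethylsilyl bicycle | CC(C)=CCC[C@@]1(C)[C@@H](CC=C(C)C)C[C@]2(CC=C(C)C)C(=O)[C@@]1(CC=C)C(=O)C([Si](C)(C)C)=C2OC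
F7 | step 11 | C1-prenyl C3-trimethylsilyl bicycle | CC(C)=CCC[C@@]1(C)[C@@H](CC=C(C)C)C[C@]2(CC=C(C)C)C(=O)[C@@]1(CC=C(C)C)C(=O)C([Si](C)(C)C)=C2OC
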